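The rate constants are those of an exercise.

What is asked for here is a leftover: L.G stands mostly as crystals Z, and gas that arrives once L has been consumed turns that stock into G.L.G.

L 0.17 M; X 33 mM (held); time 30 min

    X ⇌ G, rate k1*(csat - [G]) (k1 = 0.0047 s⁻¹, csat = 33 mM)
    L.G → Q (k2 = 0.0014 s⁻¹)
    Z ⇌ L.G, rate k3*(cs3 - [L.G]) while solid is left; crystals form when [L.G] > cs3 (cs3 = 1.7 mM, k3 = 0.029 s⁻¹)
    L + L.G → L.L.G (k4 = 0.013 M⁻¹ s⁻¹)
    L + G → L.G (k5 = 3.5 M⁻¹ s⁻¹)
    G + L.G → G.L.G (k6 = 2.0 M⁻¹ s⁻¹)

- percentages count the L that a species holds: one L.L.G counts as two
- L.G is meant together with its Z
- solid, in amounts per volume of the solution: Z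
- at the start none of G is dissolved
- run time (flask): 30 min

- midnight: doubling the saturation concentration of X, all else as stated
- dusk: doubling the dissolution coefficient of step 3, all else as stated
- winter: doubling the transfer coefficient of step 1, all else as stated
- dawn: doubling the solubility in step 3, all else as stated

- the L.G and Z together standing at 30 min, as a percentage of the L charged
- the change that raises the amount of L.G and Z together at 30 min, in percent of the L charged most ("none" if none brings more than 2 percentage points) (midnight / dusk / winter / dawn / none)
- amount of L.G and Z together at 30 min, in percent of the L charged, after midnight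

With G near zero, gas enters at 0.0547 min⁻¹ of the charge per minute, so the charge of L lasts about 18.3 min. Two extreme flasks bracket the leftover.

In the first, each G arriving after that time takes one L.G at the full rate of entry:

leftover = 35.8%

In the second, G stands at its saturation value as soon as L has been consumed, nothing was lost earlier, and dissolved L.G sits where the dissolving of Z balances its loss to G.L.G and Q:

dissolved L.G = 0.511 mM

drain = 0.01217 min⁻¹

leftover = 85.7%

This drain, the fraction of the charge leaving L.G and Z per minute, is carried forward. The dissolving coefficient 0.029 s⁻¹ is smaller than the loss coefficient of dissolved L.G, 0.0674 s⁻¹, but only by a factor of 2.32, so both steps enter the drain and neither is a rate-limiting step. The drain is slower than the entry of gas, so G should climb and the flask should stand in the upper part of the range. It should stay below the top, because Q and L.L.G form earlier and the second extreme does not count them. With the saturation value doubled, the drain becomes 0.01429 min⁻¹ and the top of the range 70.2%. This reckoning ranks no change, so it names no best one.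

The forecast gives 53% for y, dusk as the best change and 0.5% after midnight, holding that “G + L.G drains the dissolved product, fed by the crystals, at about 0.065 mM/s until 30 min”. The drain reckoned here differs from that: 0.0345 mM s⁻¹.

The simulation gives 68.7% for y, dusk as the best change with a gain of 2.8 percentage points, and 50.9% after midnight.

At 30.0 min the flask makes dissolved L.G 0.997 times as fast as it uses it, and Z holds 68.3% of the 68.7% of L.G and Z. Left until 50 min, this flask falls to 46.0%, a reading of 0.01131 min⁻¹ of the charge per minute beside the drain of 0.0122 min⁻¹. In the neighbouring flask with 0.043 M of L, the drain is 0.0481 min⁻¹. There L lasts about 4.62 min and the stock about 20.8 min more, together less than 30 min. That flask holds 0% of L.G and Z and 90.3% of G.L.G.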